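# Proposed synthesis of asperimide C by iron-catalysed double carbonylation of a 1,3-diarylpropyne

## Analysis of the target

Asperimide C (14) has four rings: a maleimide (ring A: N1, C2=O, C3, C4, C5=O), a 4-hydroxyphenyl group on C3(A) (ring B), and a 2,2-dimethylchroman-3-ol (benzo ring C fused to dihydropyran ring D: O1, C2, C3, C4, C4a, C8a). One methylene joins C7 of the chroman to C4(A). Read from the SMILES, this methylene is para to C4a and meta to O1, so ring C is a 1,2,4-trisubstituted benzene; an ortho-selective reaction of a meta-substituted phenol would not deliver this pattern cleanly. The only stereocentre is C3(D), S, a secondary carbinol between the quaternary C2 (gem-dimethyl, O1) and the benzylic C4. It has no neighbour to relay from and must be set by a catalyst or reagent. Ring A is the demanding part. Its C3=C4 bond is tetrasubstituted and unsymmetrical (aryl on C3, benzyl on C4), the N–H imide is acidic and opens with hydroxide or alkoxide, and the C4(A)–CH2–aryl methylene is doubly activated, so base or oxidant can move the double bond out of the ring or oxidise that carbon. The phenol and the secondary alcohol add further protic sites, and the O1–C2 tertiary alkyl aryl ether can ionise under strong Lewis acid. Ring A can be read as a two-carbon unit (C3, C4) flanked by two carbonyl carbons (C2, C5) bridged by one nitrogen, that is, an alkyne that has taken up two CO and one NH3. The route is built on this reading, because each alkyne carbon then receives one carbonyl whatever it carries, and the regiochemical problem of the unsymmetrical maleimide disappears.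

## Retrosynthetic reasoning

**14 to 13.** The C3=C4 double bond of ring A is removed first, giving succinimide 13. This is done because 13 is the oxidant-free product of the key step, and its two extra stereocentres need no control since both are erased again. The forward step must dehydrogenate ring A without touching C4–H2 of ring D or the carbinol. The free para-phenol of ring B is the handle: a quinone oxidant can abstract hydride from C3(A)–H through a p-quinone methide at room temperature.

**13 to 12 (key disconnection).** Four bonds of ring A are cut at once: C2–C3, C4–C5, N1–C2 and N1–C5. What remains is alkyne 12, whose two sp carbons are C3(A) and C4(A); the two carbonyl carbons and the nitrogen come from gaseous C1 and N1 reagents. The cut is made here and not at C3=C4 because it turns the hardest ring into a linear 1,3-diarylpropyne with no heterocycle, no regiochemical issue and no carbonyl chemistry before the last two steps. The forward reaction must carbonylate both alkyne carbons, close the imide with nitrogen and tolerate the phenol and the alcohol.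

**12 to 7 and 8.** The C(sp3)–C(sp) bond between the ring C methylene and the alkyne is cut. This gives benzylic bromide 7 and arylacetylene 8, two fragments of similar size, so the route is convergent. The alternative cut, aryl–alkyne, would need a terminal 3-arylpropyne and one more step. The forward reaction is a zinc acetylide (10, from lithium acetylide 9) coupling under palladium catalysis. The phenol of ring B is carried as a silyl ether (coupled product 11) only across this one operation and is freed in the same flask.

**7 to 6 to 5.** The bromide comes from the primary alcohol of diol 6. Both hydroxyls of 6 are traced to one precursor, epoxy ester 5: a single hydride reagent opens the epoxide at benzylic C4 and reduces the ester at C7. C3(D)–O is not touched, so the configuration of 5 becomes that of 6.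

**5 to 4.** The epoxide oxygen is removed to give chromene 4. 2,2-Dimethyl-2H-chromenes are the best substrate class for manganese–salen asymmetric epoxidation, so the single stereocentre is set at an early, cheap intermediate by a catalyst.

**4 to 1 and 2.** Ring D is opened at O1–C2 and at C4–C4a. The aryl–vinyl bond comes from a Heck reaction of iodophenol 1 with tertiary allylic alcohol 2 (adduct 3); the O1–C2 bond comes from acid-induced cyclodehydration of 3. The iodine of 1 fixes the ring C substitution pattern (ester para to C4a), which a Claisen-type annulation of a meta-substituted phenol would not.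

## Alternatives that were turned down

**Alternative 1:** the textbook route. Disconnection: C3=C4 and N1–C5 of ring A. Forward key step: base-mediated condensation (KOtBu) of α-keto ester A1 with arylacetamide A2, that is, aldol addition of the amide enolate, N-acylation by the ester and dehydration. Reasons against:
- A1 is an arylpyruvate. It has to be made from 7 by a two-step homologation, so the sequence is no shorter.
- A1 is largely enolised, a poor electrophile towards the amide enolate, and prone to self-condensation.
- Three O–H/N–H sites need either protection or a large excess of strong base.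
- The tertiary carbinol intermediate can dehydrate towards the exocyclic benzylidene instead of into the ring.
- The bonds are made one by one with the risk spread over several steps. It is kept only as a fallback.

**Alternative 2:** Disconnection: the C3(A)–aryl and C4(A)–CH2 bonds. Forward: two successive cross-couplings on dibromomaleimide A3, first a Suzuki arylation to bromide A4, then a Negishi coupling with benzylzinc reagent A5. Reasons against:
- Ring A is bought, not built, and each step forms one bond.
- The N–H imide is acidic and opens under aqueous base, so the Suzuki step would need N-protection and later a harsh N-deprotection.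
- Mono- against bis-arylation of the symmetrical dibromide must be controlled.
- A5 needs the C3(D) hydroxyl masked, and coupling of a benzylzinc at an electron-poor bromo-enone competes with reduction and homocoupling.
- The protecting-group traffic makes the route longer than the one chosen.

**Alternative 3:** Disconnection: O1–C2 of ring D, made last and biomimetically. Forward: Shi epoxidation of prenylphenol A6 to epoxide A7, then 6-endo opening of the epoxide by the phenol. Reasons against:
- Dioxirane epoxidation runs in carbonate buffer near pH 10, where the N–H maleimide opens and the two phenols are at risk, so protection is needed.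
- Closure of A7 has to be steered to 6-endo against the 5-exo mode, which gives the five-membered ether.
- The stereocentre would be set on the most advanced intermediate.
- A6 needs a prenyl group ortho to the hydroxyl and para to the benzylic carbon of a meta-substituted phenol, which Claisen or Friedel–Crafts chemistry gives as mixtures, and ring A still has to be made.

Key step: step 6

Assumption: silyl ether 8 is taken as a purchasable building block; if it is not, it is one silylation (TBSCl, imidazole) from 4-ethynylphenol and the count rises by one.

## Route

Step 1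
Reactants: 1 methyl 3-hydroxy-4-iodobenzoate; 2 2-methylbut-3-en-2-ol
Product: 4 methyl 2,2-dimethyl-2H-chromene-7-carboxylate, via E-allylic alcohol 3 (not isolated)
Conditions: Pd(OAc)2 (3 mol%), P(o-tol)3 (6 mol%), Et3N, MeCN, 85 °C; then solvent switch, TsOH·H2O (10 mol%), toluene, 80 °C
Reagents that add atoms: none
Why: Mizoroki–Heck arylation of a tertiary allylic alcohol can β-eliminate only away from the carbinol carbon and gives the E-styrene 3; acid then ionises the tertiary allylic alcohol to an o-quinone-methide-type cation, in which the styrene geometry can equilibrate, and oxa-6π closure of the phenol oxygen onto the tertiary carbon gives the 2H-chromene. The iodine position of 1 fixes the ester at C7.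

Step 2
Reactants: 4 methyl 2,2-dimethyl-2H-chromene-7-carboxylate
Product: 5 methyl (1aS,7bS)-2,2-dimethyl-1a,7b-dihydro-2H-oxireno[2,3-c]chromene-5-carboxylate, the (3S,4S)-3,4-epoxychroman
Conditions: (S,S)-[N,N'-bis(3,5-di-tert-butylsalicylidene)cyclohexane-1,2-diaminato]manganese chloride (3 mol%), NaOCl (aq., pH 11.3), 4-phenylpyridine N-oxide (20 mol%), CH2Cl2, 0 °C
Reagents that add atoms: sodium hypochlorite, [Na+].[O-]Cl
Why: Jacobsen–Katsuki epoxidation; cis-alkenes locked in 2,2-dimethylchromenes, especially electron-poor ones, are the privileged substrates. The (S,S)-catalyst should deliver oxygen to the face that gives the (3S,4S)-epoxide (side-on approach over the diamine backbone, arene away from the tert-butyl groups), which sets C3(D).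

Step 3
Reactants: 5 methyl (1aS,7bS)-2,2-dimethyl-1a,7b-dihydro-2H-oxireno[2,3-c]chromene-5-carboxylate
Product: 6 (3S)-7-(hydroxymethyl)-2,2-dimethyl-3,4-dihydro-2H-chromen-3-ol
Conditions: LiAlH4 (3 equiv), THF, 0 °C to rt; aq. potassium sodium tartrate
Reagents that add atoms: none
Why: Hydride opens the epoxide by SN2 attack at benzylic C4 and not at C3, which is neopentyl-like next to the gem-dimethyl carbon, so the C3–O bond and its S configuration are retained; the same reagent reduces the methyl ester to the primary alcohol.

Step 4
Reactants: 6 (3S)-7-(hydroxymethyl)-2,2-dimethyl-3,4-dihydro-2H-chromen-3-ol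
Product: 7 (3S)-7-(bromomethyl)-2,2-dimethyl-3,4-dihydro-2H-chromen-3-ol
Conditions: CBr4 (1.1 equiv), PPh3 (1.1 equiv), CH2Cl2, 0 °C
Reagents that add atoms: carbon tetrabromide, BrC(Br)(Br)Br
Why: Appel reaction; the primary benzylic alcohol forms and displaces its alkoxyphosphonium far faster than the secondary hydroxyl next to the quaternary carbon, so one equivalent of reagent should be selective.

Step 5
Reactants: 7 (3S)-7-(bromomethyl)-2,2-dimethyl-3,4-dihydro-2H-chromen-3-ol; 8 tert-butyl(4-ethynylphenoxy)dimethylsilane
Product: 12 (3S)-7-[3-(4-hydroxyphenyl)prop-2-yn-1-yl]-2,2-dimethyl-3,4-dihydro-2H-chromen-3-ol, via lithium acetylide 9 (not isolated), via alkynylzinc bromide 10 (not isolated), via silyl-protected alkyne 11 (not isolated)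
Conditions: 8 (2.2 equiv), nBuLi, THF, −78 °C; ZnBr2, 0 °C; then 7, PdCl2(DPEphos) (5 mol%), THF, rt; then Bu4NF/AcOH (1:1, excess), 0 °C
Reagents that add atoms: none
Why: Negishi alkynyl–benzyl coupling; zinc acetylides couple with benzylic bromides under palladium–DPEphos catalysis without amine or carbonate base, so the skipped diarylpropyne should not isomerise to the allene, and the excess of 10 absorbs the hydroxyl proton of 7. Buffered fluoride then cleaves the aryl silyl ether in the same flask.

Step 6
Reactants: 12 (3S)-7-[3-(4-hydroxyphenyl)prop-2-yn-1-yl]-2,2-dimethyl-3,4-dihydro-2H-chromen-3-ol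
Product: 13 3-(4-hydroxyphenyl)-4-{[(3S)-3-hydroxy-2,2-dimethyl-3,4-dihydro-2H-chromen-7-yl]methyl}pyrrolidine-2,5-dione (mixture of diastereomers at C3 and C4 of the imide)
Conditions: Fe3(CO)12 (10 mol%), NH3 (liquid, excess), CO (20 bar), THF, 120 °C, autoclave
Reagents that add atoms: carbon monoxide, [C-]#[O+]; ammonia, N
Why: Iron-carbonyl-catalysed double carbonylation of an internal alkyne with ammonia, a Reppe-type cyclocarbonylation known for diaryl, dialkyl and aryl/benzyl alkynes. Ammonia breaks Fe3(CO)12 down to mononuclear carbonyl species; at zerovalent iron the alkyne couples with two CO ligands to a maleoyl ferracycle (ferracyclopentenedione), which makes C2–C3 and C4–C5. Ammonia opens the ferracycle at one acyl carbon (N1–C2), and the amide nitrogen then closes ring A on the second acyl–iron carbon (N1–C5) in a 5-exo-trig acyl substitution; the two hydrogens given up by nitrogen are returned to C3 and C4 through iron hydride, so the succinimide is the redox-neutral product and no oxidant is needed. No regiochemical question arises, because each alkyne carbon receives one carbonyl whatever its substituent. The new stereocentres C3 and C4 of ring A form without control (the trans isomers should dominate after epimerisation under ammonia) and both are removed in step 7; the carbinol C3 of ring D is remote, not epimerisable and untouched. Required selectivities: double over single carbonylation, secured by CO pressure and the absence of phosphine ligands; nitrogen over oxygen nucleophiles, secured by the excess of ammonia over the phenol and the hindered alcohol; and no propargyl-to-allenyl isomerisation of 12, for which ammonia is too weak a base. The protic groups should be tolerated because iron carbonyl hydride chemistry operates in protic, basic media.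

Step 7
Reactants: 13 3-(4-hydroxyphenyl)-4-{[(3S)-3-hydroxy-2,2-dimethyl-3,4-dihydro-2H-chromen-7-yl]methyl}pyrrolidine-2,5-dione
Product: 14 3-(4-hydroxyphenyl)-4-{[(3S)-3-hydroxy-2,2-dimethyl-3,4-dihydro-2H-chromen-7-yl]methyl}-1H-pyrrole-2,5-dione (asperimide C)
Conditions: DDQ (1.05 equiv), 1,4-dioxane, rt
Reagents that add atoms: none
Why: Quinone dehydrogenation of a succinimide to a maleimide; hydride abstraction from C3(A)–H, benzylic and para to the free phenol, gives a p-quinone methide, and loss of the C4(A) proton is the only tautomerisation that re-aromatises ring B, so the double bond lands in the ring. This phenol-assisted path should run at room temperature, where C4–H2 of ring D and the secondary alcohol are not attacked; every diastereomer of 13 converges on 14.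

## Compound list

1 | methyl 3-hydroxy-4-iodobenzoate | COC(=O)c1ccc(I)c(O)c1 | starting material
2 | 2-methylbut-3-en-2-ol | CC(C)(O)C=C | starting material
3 | methyl 3-hydroxy-4-[(E)-3-hydroxy-3-methylbut-1-en-1-yl]benzoate | COC(=O)c1ccc(/C=C/C(C)(C)O)c(O)c1 | intermediate (not isolated)
4 | methyl 2,2-dimethyl-2H-chromene-7-carboxylate | COC(=O)c1ccc2C=CC(C)(C)Oc2c1 | intermediate
5 | methyl (1aS,7bS)-2,2-dimethyl-1a,7b-dihydro-2H-oxireno[2,3-c]chromene-5-carboxylate | CC1(C)Oc2cc(C(=O)OC)ccc2[C@@H]2O[C@H]12 | intermediate
6 | (3S)-7-(hydroxymethyl)-2,2-dimethyl-3,4-dihydro-2H-chromen-3-ol | CC1(C)Oc2cc(CO)ccc2C[C@@H]1O | intermediate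
7 | (3S)-7-(bromomethyl)-2,2-dimethyl-3,4-dihydro-2H-chromen-3-ol | CC1(C)Oc2cc(CBr)ccc2C[C@@H]1O | intermediate
8 | tert-butyl(4-ethynylphenoxy)dimethylsilane | C#Cc1ccc(O[Si](C)(C)C(C)(C)C)cc1 | starting material
9 | lithium {4-[(tert-butyldimethylsilyl)oxy]phenyl}acetylide | [Li]C#Cc1ccc(O[Si](C)(C)C(C)(C)C)cc1 | intermediate (not isolated)
10 | ({4-[(tert-butyldimethylsilyl)oxy]phenyl}ethynyl)zinc bromide | Br[Zn]C#Cc1ccc(O[Si](C)(C)C(C)(C)C)cc1 | intermediate (not isolated)
11 | (3S)-7-(3-{4-[(tert-butyldimethylsilyl)oxy]phenyl}prop-2-yn-1-yl)-2,2-dimethyl-3,4-dihydro-2H-chromen-3-ol | CC1(C)Oc2cc(CC#Cc3ccc(O[Si](C)(C)C(C)(C)C)cc3)ccc2C[C@@H]1O | intermediate (not isolated)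
12 | (3S)-7-[3-(4-hydroxyphenyl)prop-2-yn-1-yl]-2,2-dimethyl-3,4-dihydro-2H-chromen-3-ol | CC1(C)Oc2cc(CC#Cc3ccc(O)cc3)ccc2C[C@@H]1O | intermediate
13 | 3-(4-hydroxyphenyl)-4-{[(3S)-3-hydroxy-2,2-dimethyl-3,4-dihydro-2H-chromen-7-yl]methyl}pyrrolidine-2,5-dione (imide stereocentres not defined) | CC1(C)Oc2cc(CC3C(c4ccc(O)cc4)C(=O)NC3=O)ccc2C[C@@H]1O | intermediate
14 | 3-(4-hydroxyphenyl)-4-{[(3S)-3-hydroxy-2,2-dimethyl-3,4-dihydro-2H-chromen-7-yl]methyl}-1H-pyrrole-2,5-dione (asperimide C) | CC1(C)Oc2cc(CC3=C(c4ccc(O)cc4)C(=O)NC3=O)ccc2C[C@@H]1O | target

## Step count and risk assessment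

Total step count: 7. Longest linear sequence: 7 steps (from 1 to 14); 8 enters at step 5 without steps of its own.

**Step 6 (key step).** The carbonylation may stop after one CO (acrylamide-type products). The skipped alkyne may isomerise to the allene before it is carbonylated. Excess ammonia may open the imide to the diamide, and the phenoxide may tie up the iron catalyst. Fallback, using known condensation chemistry, from 7 to 14:
- The sodium enolate of commercial ethyl 1,3-dithiane-2-carboxylate (NaH, 1.0 equiv, THF/DMF, 0 °C) is alkylated with 7 to give ethyl 2-{[(3S)-3-hydroxy-2,2-dimethyl-3,4-dihydro-2H-chromen-7-yl]methyl}-1,3-dithiane-2-carboxylate F1.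
- The dithiane is removed (MeI, CaCO3, aq. MeCN, 50 °C) to give ethyl 3-[(3S)-3-hydroxy-2,2-dimethyl-3,4-dihydro-2H-chromen-7-yl]-2-oxopropanoate F2.
- F2 is condensed with 2-(4-hydroxyphenyl)acetamide A2 (KOtBu in excess, THF, 0 °C to rt, acidic work-up) to give 14 directly.

**Step 7.** Over-oxidation is the main danger: a second hydride abstraction at the doubly activated methylene of the product through an extended quinone methide, or at C4 of ring D. Nucleophiles may also trap the quinone methide before it tautomerises. Fallback from 13 to 14, which replaces hydride abstraction by enolate chemistry: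
- Deprotonation with LiN(SiMe3)2 (4.2 equiv, THF, −78 °C) and selenenylation of the more acidic, aryl-bearing C3(A) with PhSeCl (1.0 equiv) gives 3-(4-hydroxyphenyl)-4-{[(3S)-3-hydroxy-2,2-dimethyl-3,4-dihydro-2H-chromen-7-yl]methyl}-3-(phenylselanyl)pyrrolidine-2,5-dione F3.
- Oxidation with H2O2 (0 °C) and selenoxide syn-elimination, which can only take the C4(A) hydrogen, gives 14.

**Step 5.** The hydroxyl of 7 may protonate the zinc acetylide faster than expected, the acetylide may homocouple, and the propyne may isomerise to the allene during desilylation. Fallback from 7 to 12, which forms the aryl–alkyne bond instead and needs no protecting group: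
- Ethynylmagnesium bromide (3 equiv) with CuBr (10 mol%) in THF at reflux gives (3S)-2,2-dimethyl-7-(prop-2-yn-1-yl)-3,4-dihydro-2H-chromen-3-ol F4.
- Sonogashira coupling of F4 with 4-iodophenol (PdCl2(PPh3)2, CuI, Et3N, THF, rt) gives 12.

**Step 3.** Regioselectivity of the hydride opening may be lost, or aluminium species may rearrange the epoxide to the achiral 3-ketone, whose reduction would erode the enantiomeric purity. Fallback from 5 to 6, which sets the stereocentre by ketone reduction:
- Meinwald rearrangement (BF3·OEt2, catalytic, CH2Cl2, −20 °C) gives methyl 2,2-dimethyl-3-oxo-3,4-dihydro-2H-chromene-7-carboxylate F5.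
- Corey–Bakshi–Shibata reduction with (R)-2-methyl-CBS-oxazaborolidine and BH3·SMe2 gives methyl (3S)-3-hydroxy-2,2-dimethyl-3,4-dihydro-2H-chromene-7-carboxylate F6. The R catalyst is the enantiomer predicted by the large/small model, with the quaternary carbon as the large group.
- LiAlH4 reduces the ester of F6 to give 6.

## Further compounds

F1 | step 6 | ethyl 2-{[(3S)-3-hydroxy-2,2-dimethyl-3,4-dihydro-2H-chromen-7-yl]methyl}-1,3-dithiane-2-carboxylate | CC1(C)Oc2cc(CC3(C(=O)OCC)SCCCS3)ccc2C[C@@H]1O
F2 | step 6 | ethyl 3-[(3S)-3-hydroxy-2,2-dimethyl-3,4-dihydro-2H-chromen-7-yl]-2-oxopropanoate | CC1(C)Oc2cc(CC(=O)C(=O)OCC)ccc2C[C@@H]1O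
F3 | step 7 | 3-(4-hydroxyphenyl)-4-{[(3S)-3-hydroxy-2,2-dimethyl-3,4-dihydro-2H-chromen-7-yl]methyl}-3-(phenylselanyl)pyrrolidine-2,5-dione | CC1(C)Oc2cc(CC3C(=O)NC(=O)C3([Se]c3ccccc3)c3ccc(O)cc3)ccc2C[C@@H]1O
F4 | step 5 | (3S)-2,2-dimethyl-7-(prop-2-yn-1-yl)-3,4-dihydro-2H-chromen-3-ol | CC1(C)Oc2cc(CC#C)ccc2C[C@@H]1O
F5 | step 3 | methyl 2,2-dimethyl-3-oxo-3,4-dihydro-2H-chromene-7-carboxylate | CC1(C)Oc2cc(C(=O)OC)ccc2CC1=O
F6 | step 3 | methyl (3S)-3-hydroxy-2,2-dimethyl-3,4-dihydro-2H-chromene-7-carboxylate | CC1(C)Oc2cc(C(=O)OC)ccc2C[C@@H]1O
A1 | alternative 1 | methyl 3-[(3S)-3-hydroxy-2,2-dimethyl-3,4-dihydro-2H-chromen-7-yl]-2-oxopropanoate | CC1(C)Oc2cc(CC(=O)C(=O)OC)ccc2C[C@@H]1O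
A2 | alternative 1 | 2-(4-hydroxyphenyl)acetamide | NC(=O)Cc1ccc(O)cc1
A3 | alternative 2 | 3,4-dibromo-1H-pyrrole-2,5-dione | O=C1NC(=O)C(Br)=C1Br
A4 | alternative 2 | 3-bromo-4-(4-hydroxyphenyl)-1H-pyrrole-2,5-dione | O=C1NC(=O)C(c2ccc(O)cc2)=C1Br
A5 | alternative 2 | ({(3S)-3-[(tert-butyldimethylsilyl)oxy]-2,2-dimethyl-3,4-dihydro-2H-chromen-7-yl}methyl)zinc bromide | CC1(C)Oc2cc(C[Zn]Br)ccc2C[C@@H]1O[Si](C)(C)C(C)(C)C
A6 | alternative 3 | 3-(4-hydroxyphenyl)-4-{[3-hydroxy-4-(3-methylbut-2-en-1-yl)phenyl]methyl}-1H-pyrrole-2,5-dione | CC(C)=CCc1ccc(CC2=C(c3ccc(O)cc3)C(=O)NC2=O)cc1O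
A7 | alternative 3 | 4-[(4-{[(2S)-3,3-dimethyloxiran-2-yl]methyl}-3-hydroxyphenyl)methyl]-3-(4-hydroxyphenyl)-1H-pyrrole-2,5-dione | CC1(C)O[C@H]1Cc1ccc(CC2=C(c3ccc(O)cc3)C(=O)NC2=O)cc1O
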